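**Plan**
Retrosynthesis: after removal of two benzyl groups and the 5-O-methyl group, ring C is cut at O1–C2 (oxidative cyclisation of a 2'-hydroxychalcone), at C2–C3 (Claisen–Schmidt condensation) and at C4–C4a (Friedel–Crafts acetylation).
Ring A is then cut at C4a–C8a and C5–C6. It has 7-OMe and 8-OMe on neighbouring carbons between the oxygen-bearing C6 and C8a, which are para to each other; this is the pattern of dimethyl squarate enlarged by a two-carbon enol ether unit (C5, C4a).
Forward: 1-methoxyvinyllithium adds to dimethyl squarate (C5–C6), thermolysis builds ring A (C4a–C8a), the hydroquinone is acetylated and monobenzylated, ring B arrives preformed as an aldehyde, ring C closes last, and one Lewis-acid step frees the three hydroxyls.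
Stereochemistry: the target is achiral; the racemic carbinol centre of the squarate adduct vanishes on aromatisation, and the E-alkene of the chalcone and the racemic centres of the transient intermediates are consumed on the way to the flavone.

Key step: step 2

Remark: hydroquinone 7 and ketone 8 are oxygen-sensitive, so steps 2 to 4 are assumed to run under argon in degassed solvents, with 7 carried into step 3 without storage. Compound 4 has an acid-labile enol ether and is purified on triethylamine-deactivated silica.

Step 1
Reactants: 1 methyl vinyl ether (methoxyethene); 2 dimethyl squarate (3,4-dimethoxycyclobut-3-ene-1,2-dione)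
Product: 4 rac-4-hydroxy-2,3-dimethoxy-4-(1-methoxyethenyl)cyclobut-2-en-1-one, via 1-methoxyvinyllithium 3 (not isolated)
Conditions: 1 (1.5 equiv), t-BuLi (1.15 equiv), THF, −78 → 0 °C; then added to 2, THF, −78 °C; sat. aq. NH4Cl, −78 °C
Reagents that add atoms: none
Why: tert-Butyllithium removes the α-hydrogen of the enol ether and the resulting alkenyllithium should add once, in 1,2-fashion, to one of the two equivalent carbonyl groups of the squarate ester at −78 °C, where the lithium alkoxide is inert to a second addition (organolithium 1,2-addition to a vinylogous ester carbonyl); the carbinol centre forms as a racemate and is destroyed in step 2.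

Step 2
Reactants: 4 rac-4-hydroxy-2,3-dimethoxy-4-(1-methoxyethenyl)cyclobut-2-en-1-one
Product: 7 2,3,5-trimethoxybenzene-1,4-diol, via dienylketene 5 (not isolated), via cyclohexadienone 6 (not isolated)
Conditions: degassed PhMe (0.02 M), 110 °C, Ar
Reagents that add atoms: none
Why: Heating should open the bond between the carbonyl carbon and the carbinol carbon of the cyclobutenone in a conrotatory 4π electrocyclic reaction to the (3Z)-dienylketene 5, whose ketene carbon (future C8a) then bonds to the terminal CH2 of the methoxyvinyl group (future C4a), and the cyclohexa-2,4-dienone 6 so formed enolises to the aromatic hydroquinone 7. The closest known reaction type is the thermal ring expansion of 4-alkenyl-4-hydroxycyclobutenones made from squarate esters to substituted hydroquinones. Ring A closes by a thermal disrotatory 6π electrocyclisation across the ketene C=C, the central enol C=C and the vinyl C=C, which forms the single new ring bond C4a–C8a. No stereocentre is created; the racemic carbinol carbon of 4 becomes the sp2 carbon C6. The step needs torquoselectivity, namely inward rotation of the methoxyvinyl group so that it ends cis to the ketene, and this is secured by the carbinol hydroxyl, a lone-pair donor that rotates outward, which also keeps the hydroxyl away from the ketene and so avoids lactonisation to a butenolide. Regiochemistry is fixed because only one ring bond can open and the vinyl group offers one terminus, so 7-OMe and 8-OMe come from the squarate, 5-OMe and C4a–H from the enol ether, and the hydroxyls at C6 and C8a from the two squarate carbonyl oxygens.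

Step 3
Reactants: 7 2,3,5-trimethoxybenzene-1,4-diol
Product: 8 1-(2,5-dihydroxy-3,4,6-trimethoxyphenyl)ethan-1-one
Conditions: AcOH, BF3·OEt2 (3 equiv), 80 °C, Ar; then H2O
Reagents that add atoms: acetic acid, CC(=O)O
Why: Friedel–Crafts C-acetylation with the acetic acid–BF3 system is standard for polymethoxylated phenols and hydroquinones, and the single unsubstituted ring position (future C4a), ortho to the C8a hydroxyl, is the only site available, so the regiochemistry is unambiguous.

Step 4
Reactants: 8 1-(2,5-dihydroxy-3,4,6-trimethoxyphenyl)ethan-1-one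
Product: 9 1-[5-(benzyloxy)-2-hydroxy-3,4,6-trimethoxyphenyl]ethan-1-one
Conditions: BnBr (1.05 equiv), K2CO3 (1.1 equiv), acetone, reflux, Ar
Reagents that add atoms: benzyl bromide, BrCc1ccccc1
Why: Williamson etherification with a weak base and one equivalent of halide should alkylate only the 5-hydroxyl (future 6-OH), because the 2-hydroxyl is held in a hydrogen bond to the acetyl carbonyl and is much less nucleophilic.

Step 5
Reactants: 10 2-hydroxy-6-methoxybenzaldehyde
Product: 11 2-(benzyloxy)-6-methoxybenzaldehyde
Conditions: BnBr, K2CO3, DMF, 60 °C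
Reagents that add atoms: benzyl bromide, BrCc1ccccc1
Why: Williamson etherification masks the acidic phenol, which as its phenoxide would deactivate the aldehyde in the base-mediated condensation that follows.

Step 6
Reactants: 9 1-[5-(benzyloxy)-2-hydroxy-3,4,6-trimethoxyphenyl]ethan-1-one; 11 2-(benzyloxy)-6-methoxybenzaldehyde
Product: 13 (E)-1-[5-(benzyloxy)-2-hydroxy-3,4,6-trimethoxyphenyl]-3-[2-(benzyloxy)-6-methoxyphenyl]prop-2-en-1-one, via aldol adduct 12 (not isolated)
Conditions: KOH (50% aq.), EtOH, rt, Ar; then dil. HCl
Reagents that add atoms: none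
Why: Claisen–Schmidt condensation, in which the non-enolisable aldehyde 11 accepts the enolate of 9 and the aldol adduct 12 loses water by E1cB elimination to the conjugated enone in its thermodynamically favoured E geometry.

Step 7
Reactants: 13 (E)-1-[5-(benzyloxy)-2-hydroxy-3,4,6-trimethoxyphenyl]-3-[2-(benzyloxy)-6-methoxyphenyl]prop-2-en-1-one
Product: 15 6-(benzyloxy)-2-[2-(benzyloxy)-6-methoxyphenyl]-5,7,8-trimethoxy-4H-chromen-4-one, via flavanone 14 (not isolated)
Conditions: I2 (10 mol %), DMSO, 120 °C
Reagents that add atoms: none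
Why: Iodine-catalysed oxidative cyclisation of a 2'-hydroxychalcone in DMSO, in which the phenol closes ring C by 6-endo oxa-Michael addition to the flavanone 14 and iodine dehydrogenates it to the flavone while DMSO reoxidises the hydrogen iodide, conditions that aryl methyl and benzyl ethers are expected to tolerate.

Step 8
Reactants: 15 6-(benzyloxy)-2-[2-(benzyloxy)-6-methoxyphenyl]-5,7,8-trimethoxy-4H-chromen-4-one
Product: 16 5,6,2'-trihydroxy-7,8,6'-trimethoxyflavone [5,6-dihydroxy-2-(2-hydroxy-6-methoxyphenyl)-7,8-dimethoxy-4H-chromen-4-one]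
Conditions: BCl3 (5 equiv), pentamethylbenzene (6 equiv), CH2Cl2, −78 → 0 °C; then H2O
Reagents that add atoms: none
Why: Lewis-acid ether cleavage, in which BCl3 should remove both benzyl groups at low temperature (the benzyl cations being trapped by pentamethylbenzene) and cleave the 5-OMe selectively, because only this methyl ether is peri to the C4 carbonyl and forms a six-membered boron chelate, whereas the 7-, 8- and 6'-methoxy groups have no such assistance.

**Compound list**
1 | methyl vinyl ether (methoxyethene) | COC=C | starting material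
2 | dimethyl squarate (3,4-dimethoxycyclobut-3-ene-1,2-dione) | COC1=C(OC)C(=O)C1=O | starting material
3 | 1-methoxyvinyllithium | [Li]C(=C)OC | intermediate
4 | rac-4-hydroxy-2,3-dimethoxy-4-(1-methoxyethenyl)cyclobut-2-en-1-one | COC(=C)C1(O)C(OC)=C(OC)C1=O | intermediate
5 | (3Z)-4-hydroxy-2,3,5-trimethoxyhexa-1,3,5-trien-1-one (dienylketene) | COC(=C)/C(O)=C(OC)\C(OC)=C=O | intermediate
6 | 4-hydroxy-2,3,5-trimethoxycyclohexa-2,4-dien-1-one | COC1=C(O)C(OC)=C(OC)C(=O)C1 | intermediate
7 | 2,3,5-trimethoxybenzene-1,4-diol | COc1cc(O)c(OC)c(OC)c1O | intermediate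
8 | 1-(2,5-dihydroxy-3,4,6-trimethoxyphenyl)ethan-1-one | CC(=O)c1c(O)c(OC)c(OC)c(O)c1OC | intermediate
9 | 1-[5-(benzyloxy)-2-hydroxy-3,4,6-trimethoxyphenyl]ethan-1-one | CC(=O)c1c(O)c(OC)c(OC)c(OCc2ccccc2)c1OC | intermediate
10 | 2-hydroxy-6-methoxybenzaldehyde | COc1cccc(O)c1C=O | starting material
11 | 2-(benzyloxy)-6-methoxybenzaldehyde | COc1cccc(OCc2ccccc2)c1C=O | intermediate
12 | rac-1-[5-(benzyloxy)-2-hydroxy-3,4,6-trimethoxyphenyl]-3-[2-(benzyloxy)-6-methoxyphenyl]-3-hydroxypropan-1-one (aldol adduct) | COc1cccc(OCc2ccccc2)c1C(O)CC(=O)c1c(O)c(OC)c(OC)c(OCc2ccccc2)c1OC | intermediate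
13 | (E)-1-[5-(benzyloxy)-2-hydroxy-3,4,6-trimethoxyphenyl]-3-[2-(benzyloxy)-6-methoxyphenyl]prop-2-en-1-one | COc1cccc(OCc2ccccc2)c1/C=C/C(=O)c1c(O)c(OC)c(OC)c(OCc2ccccc2)c1OC | intermediate
14 | rac-6-(benzyloxy)-2-[2-(benzyloxy)-6-methoxyphenyl]-5,7,8-trimethoxy-2,3-dihydro-4H-chromen-4-one (flavanone) | COc1cccc(OCc2ccccc2)c1C1CC(=O)c2c(OC)c(OCc3ccccc3)c(OC)c(OC)c2O1 | intermediate
15 | 6-(benzyloxy)-2-[2-(benzyloxy)-6-methoxyphenyl]-5,7,8-trimethoxy-4H-chromen-4-one | COc1cccc(OCc2ccccc2)c1-c1cc(=O)c2c(OC)c(OCc3ccccc3)c(OC)c(OC)c2o1 | intermediate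
16 | 5,6,2'-trihydroxy-7,8,6'-trimethoxyflavone | COc1cccc(O)c1-c1cc(=O)c2c(O)c(O)c(OC)c(OC)c2o1 | target

**Step count**
Total: 8 steps. Longest linear sequence: 7 steps (steps 1, 2, 3, 4, 6, 7, 8); step 5 is a one-step side branch.

**Steps most likely to fail**

Step 3. The electron-rich hydroquinone may oxidise to the quinone during transfer and heating, BF3 may strip the methyl ether next to the new ketone on prolonged heating, or acetylation may stop at oxygen. The fallback replaces electrophilic substitution by directed metalation and sets out from 7. Both hydroxyls would be protected (MOMCl, i-Pr2NEt, CH2Cl2, 0 °C) as 2,3,5-trimethoxy-1,4-bis(methoxymethoxy)benzene F1. Ortho-lithiation at the only ring hydrogen, flanked by OMOM and OMe (n-BuLi, TMEDA, THF, −78 → 0 °C), should give [2,5-bis(methoxymethoxy)-3,4,6-trimethoxyphenyl]lithium F2. Acylation with N-methoxy-N-methylacetamide at −78 °C should give 1-[2,5-bis(methoxymethoxy)-3,4,6-trimethoxyphenyl]ethan-1-one F3, and acetal cleavage (HCl, MeOH, 40 °C) comes back to the route at 8.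

Step 6. Both partners are di-ortho-substituted, so enolate addition may stall, and long exposure to strong base may lead to disproportionation of the aldehyde or retro-aldol cleavage. The fallback builds ring C through a 1,3-diketone and sets out from 11 and 9. Pinnick oxidation of 11 (NaClO2, NaH2PO4, 2-methylbut-2-ene, t-BuOH–H2O) should give 2-(benzyloxy)-6-methoxybenzoic acid F4, which (COCl)2 and catalytic DMF convert into 2-(benzyloxy)-6-methoxybenzoyl chloride F5. O-Acylation of 9 in pyridine should give 2-acetyl-4-(benzyloxy)-3,5,6-trimethoxyphenyl 2-(benzyloxy)-6-methoxybenzoate F6. Baker–Venkataraman rearrangement (KOH, pyridine, 50 °C) should give 1-[5-(benzyloxy)-2-hydroxy-3,4,6-trimethoxyphenyl]-3-[2-(benzyloxy)-6-methoxyphenyl]propane-1,3-dione F7, and cyclodehydration (cat. H2SO4, AcOH, 60 °C) comes back to the route at 15, bypassing 13 and step 7.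

Step 8. Once O6 is bound to boron, the neighbouring 7-OMe may also be cleaved; benzyl cations may alkylate the electron-rich rings; or one ether may survive. The fallback separates the two events and sets out from 15. Hydrogenolysis (H2, Pd/C, EtOAc–MeOH, rt) should give 6-hydroxy-2-(2-hydroxy-6-methoxyphenyl)-5,7,8-trimethoxy-4H-chromen-4-one F8. Chelation-controlled demethylation of the 5-methyl ether alone (AlCl3, MeCN, rt; then dil. HCl) then arrives at 16.

**Further compounds**
F1 | step 3 | 2,3,5-trimethoxy-1,4-bis(methoxymethoxy)benzene | COc1cc(OCOC)c(OC)c(OC)c1OCOC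
F2 | step 3 | [2,5-bis(methoxymethoxy)-3,4,6-trimethoxyphenyl]lithium | COc1c([Li])c(OCOC)c(OC)c(OC)c1OCOC
F3 | step 3 | 1-[2,5-bis(methoxymethoxy)-3,4,6-trimethoxyphenyl]ethan-1-one | CC(=O)c1c(OCOC)c(OC)c(OC)c(OCOC)c1OC
F4 | step 6 | 2-(benzyloxy)-6-methoxybenzoic acid | COc1cccc(OCc2ccccc2)c1C(=O)O
F5 | step 6 | 2-(benzyloxy)-6-methoxybenzoyl chloride | COc1cccc(OCc2ccccc2)c1C(Cl)=O
F6 | step 6 | 2-acetyl-4-(benzyloxy)-3,5,6-trimethoxyphenyl 2-(benzyloxy)-6-methoxybenzoate | COc1cccc(OCc2ccccc2)c1C(=O)Oc1c(OC)c(OC)c(OCc2ccccc2)c(OC)c1C(C)=O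
F7 | step 6 | 1-[5-(benzyloxy)-2-hydroxy-3,4,6-trimethoxyphenyl]-3-[2-(benzyloxy)-6-methoxyphenyl]propane-1,3-dione | COc1cccc(OCc2ccccc2)c1C(=O)CC(=O)c1c(O)c(OC)c(OC)c(OCc2ccccc2)c1OC
F8 | step 8 | 6-hydroxy-2-(2-hydroxy-6-methoxyphenyl)-5,7,8-trimethoxy-4H-chromen-4-one | COc1cccc(O)c1-c1cc(=O)c2c(OC)c(O)c(OC)c(OC)c2o1
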